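The route rests on cutting C10–C11, the bond between the gem-dimethyl quaternary carbon and the chain, right beside the oxolane ring (O, C6, C7, C8, C9; jatrophane numbering). Because the ring oxygen on C9 is vicinal to tertiary C10, this oxolane can be born from an oxane (O, C6–C10) carrying a C9 mesylate. An alkynylalane ionises the mesylate, oxygen slips from C10 to C9 with inversion, and the alkynyl ligand caps C10. One operation contracts the ring, sets C9, builds the quaternary carbon and joins two halves of similar size. The precursor pair is a linalool-derived pyranoid mesylate and a furyl alkyne; the furan later becomes the cyclopentenone.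

Key step: step 7

Atom labels: C1(H)=C2(Me)–C3(=O)–C4(=C5H)–C15(OAc) is the cyclopentenone. C6(Me)–C7–C8–C9 plus O is the oxolane, C10 the CMe2 carbon, C11–C12 the CH2CH2 link, C13 the CHMe centre and C14 the macrocyclic ketone.

Assumption: (S)-(+)-linalool, (S)-but-3-yn-2-ol and 4,5-dimethylfuran-2-carbaldehyde are bought, the two chiral ones in high enantiomeric purity.

Step 1
Reactants: 1 (S)-(+)-linalool
Product: 2 (3S,6R)-6,7-epoxylinalool
Conditions: D-fructose-derived Shi ketone (1,2:4,5-di-O-isopropylidene-β-D-erythro-2,3-hexodiulo-2,6-pyranose, 30 mol %), Oxone (2KHSO5·KHSO4·K2SO4), K2CO3, Bu4NHSO4 (cat.), MeCN–CH2(OMe)2/aq. Na2B4O7 buffer, 0 °C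
Reagents that add atoms: potassium peroxymonosulfate (active salt of Oxone), [K+].[O-]S(=O)(=O)OO
Why: Shi asymmetric epoxidation, in which the dioxirane of the D-fructose-derived ketone attacks the electron-rich trisubstituted C9=C10 alkene through a spiro transition state on the face that gives 9R, while the monosubstituted vinyl group is left alone and C6 is carried over from linalool.

Step 2
Reactants: 2 (3S,6R)-6,7-epoxylinalool
Product: 4 (3R,6S)-6-ethenyl-2,2,6-trimethyloxan-3-ol (pyranoid linalool oxide), via trimethylsilyl ether 3 (not isolated)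
Conditions: TMSOTf, 2,6-lutidine, MeNO2, −20 to 0 °C; then 1 M HCl, THF, 0 °C
Reagents that add atoms: none
Why: Silyl-triflate-promoted 6-endo-tet epoxide opening, in which strong O-silylation makes the transition state cation-like so that the C6 oxygen attacks the tertiary carbon C10 (Markovnikov sense), the C9–O bond is never broken so C9 stays R, and the labile silyl ether falls off in the acidic work-up.

Step 3
Reactants: 4 (3R,6S)-6-ethenyl-2,2,6-trimethyloxan-3-ol
Product: 5 (3R,6S)-6-ethenyl-2,2,6-trimethyloxan-3-yl methanesulfonate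
Conditions: MsCl, Et3N, CH2Cl2, 0 °C
Reagents that add atoms: methanesulfonyl chloride, CS(=O)(=O)Cl
Why: Sulfonylation through sulfene works on the hindered secondary alcohol without breaking the C9–O bond, so C9 stays R and the leaving group sits cis to the C6 methyl group, where it can lie equatorial and antiperiplanar to the O–C10 ring bond.

Step 4
Reactants: 6 (S)-but-3-yn-2-ol
Product: 7 (S)-but-3-yn-2-yl methanesulfonate
Conditions: MsCl, Et3N, CH2Cl2, −78 to 0 °C
Reagents that add atoms: methanesulfonyl chloride, CS(=O)(=O)Cl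
Why: Standard sulfonylation on oxygen, which leaves the carbinol configuration (S) untouched and arms the propargylic position for palladium.

Step 5
Reactants: 7 (S)-but-3-yn-2-yl methanesulfonate; 8 4,5-dimethylfuran-2-carbaldehyde
Product: 10 (1R,2R)-1-(4,5-dimethylfuran-2-yl)-2-methylbut-3-yn-1-ol, via allenylindium reagent 9 (not isolated)
Conditions: Pd(dppf)Cl2 (5 mol %), InI, THF–HMPA, rt
Reagents that add atoms: none
Why: Marshall-type propargylation, in which zerovalent palladium opens the mesylate anti (SN2′), InI transmetalates with retention to the allenylindium 9, and this adds to the aldehyde through a cyclic SE2′ transition state, so that C13 (R) results from net inversion of the carbinol carbon of 7 and C14 (R) from the anti preference of the cyclic transition state.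

Step 6
Reactants: 10 (1R,2R)-1-(4,5-dimethylfuran-2-yl)-2-methylbut-3-yn-1-ol
Product: 11 TBS ether of 10
Conditions: TBSCl, imidazole, DMF, rt
Reagents that add atoms: tert-butyldimethylsilyl chloride, CC(C)(C)[Si](C)(C)Cl
Why: Standard silylation that masks the carbinol for the organometallic step and later serves as the non-chelating polar group on C14 that steers the formation of C15.

Step 7
Reactants: 5 (3R,6S)-6-ethenyl-2,2,6-trimethyloxan-3-yl methanesulfonate; 11 TBS ether of 10
Product: 15 oxolane enyne (6S,9S,13R,14R), via lithium acetylide 12 (not isolated), via alkynylalane 13 (not isolated), via bicyclic oxonium ion 14 (not isolated)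
Conditions: 11, n-BuLi, toluene, −78 °C; Me2AlCl, −78 to 0 °C; then 5, CH2Cl2–toluene, −40 °C to rt; aqueous work-up
Reagents that add atoms: none
Why: Proposed new method: the Lewis acidic aluminium centre of 13 pulls off the equatorial C9 mesylate while the antiperiplanar ring oxygen displaces it from the rear (3-exo-tet participation), giving the 1-oxoniabicyclo[3.1.0]hexane ion 14 paired with an alkynyl(mesyloxy)aluminate; strain release then breaks the O–C10 bond, where tertiary cation character is largest, and the aluminate hands its alkynyl ligand to C10. The closest known reaction types are the coupling of alkynylalanes with tertiary alkyl halides and sulfonates, the organoaluminium-promoted ionisation–rearrangement–ligand transfer of sulfonates (Beckmann and pinacol-type variants), and the ring contraction of pyranoside 2-sulfonates to 2,5-anhydro sugars; their merger with a carbon nucleophile on an oxane is untested. The oxolane is closed by this net 1,2-oxygen shift, so the six-membered ring O/C6–C10 becomes the five-membered ring O/C6–C9 and C10 is expelled as the exocyclic quaternary carbon. C9 is set by stereospecific inversion (R to S), which places C10 trans to the C6 vinyl group, whereas C6, C13 and C14 are spectators and C10 is not stereogenic. The step needs capture at C10 rather than at C9, no cleavage of the allylic O–C6 bond, and C–C bond formation faster than proton loss or methyl transfer: cation stability and relief of small-ring strain direct attack to C10, cleavage of O–C6 would keep the strained ring, and the tight base-free ion pair together with the higher transfer aptitude of alkynyl over methyl on aluminium favours alkynylation.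

Step 8
Reactants: 15 oxolane enyne
Product: 17 alkynyl aldehyde (6S,9S,13R,14R), via vicinal diol 16 (not isolated)
Conditions: OsO4 (2 mol %), NaIO4, 2,6-lutidine, dioxane–H2O, rt
Reagents that add atoms: sodium periodate, [Na+].[O-]I(=O)(=O)=O
Why: Lemieux–Johnson oxidative cleavage, in which OsO4 dihydroxylates the only alkene (the hindered alkyne and the furan react much more slowly) and NaIO4 cleaves the diol, unmasking the non-enolisable C5 aldehyde on quaternary C6 without touching its configuration.

Step 9
Reactants: 17 alkynyl aldehyde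
Product: 19 saturated furyl aldehyde (6S,9S,13R,14R), via cis-alkene 18 (not isolated)
Conditions: H2 (1 atm), Pd/C, EtOAc, rt
Reagents that add atoms: none
Why: Heterogeneous catalytic hydrogenation saturates the C11≡C12 alkyne through the cis-alkene, while the trisubstituted furan, the hindered aldehyde and the furfuryl silyl ether are attacked far more slowly at one atmosphere in a neutral solvent, and no stereocentre is touched.

Step 10
Reactants: 19 saturated furyl aldehyde
Product: 22 4-hydroxycyclopentenone aldehyde (6S,9S,13R,14R,15R), via furan endoperoxide 20 (not isolated), via Z-enedione 21 (not isolated)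
Conditions: O2, tetraphenylporphyrin (cat.), visible light, CH2Cl2, −78 °C; Me2S, −78 °C to rt; then i-Pr2NEt (cat.), 0 °C to rt, short contact
Reagents that add atoms: dioxygen, O=O
Why: Furan photooxygenation–reduction–aldol cascade, in which [4+2] addition of singlet oxygen and Me2S reduction unmask the Z-enedione, whose methyl ketone carbon C4 closes 5-(enolexo)-exo-trig onto the C15 ketone, the new C15 carbinol being set under polar Felkin–Anh control by the 14R silyloxy centre (OTBS anti to the incoming C4, hydrogen on the C1 side), which is the spatial arrangement of the target (descriptor R here only because C1 outranks the CH2 carbon C4).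

Step 11
Reactants: 22 4-hydroxycyclopentenone aldehyde
Product: 25 macrocyclic aldol diol (mixture at C4 and C5), via silyloxydiene 23 (not isolated), via bis-silyl aldol 24 (not isolated)
Conditions: TMSOTf, i-Pr2NEt, CH2Cl2 (1 mM), −78 to 0 °C; then 1 M HCl, THF, 0 °C
Reagents that add atoms: none
Why: One-pot enol silane formation and intramolecular Mukaiyama aldol addition under high dilution, in which soft enolisation can only occur at C4 (C15 bears no hydrogen and no other ketone is present), the non-enolisable C5 aldehyde is the only electrophile, the C15 hydroxyl is silylated in passing against retro-aldol, and the new centres C4 and C5 are erased in the next step.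

Step 12
Reactants: 25 macrocyclic aldol diol
Product: 27 cross-conjugated dienone acetate with 14-OTBS, via diacetate 26 (not isolated)
Conditions: Ac2O, Et3N, DMAP (cat.), CH2Cl2, rt; then DBU, 0 °C to rt
Reagents that add atoms: acetic anhydride, CC(=O)OC(C)=O
Why: DMAP-catalysed exhaustive acetylation caps the tertiary C15 hydroxyl and turns the C5 hydroxyl into a leaving group, and DBU then triggers E1cB elimination to the exocyclic C4=C5 alkene, which should adopt the E geometry (C6 anti to the C3 carbonyl) that avoids the clash with the carbonyl and fits the twelve-membered ring.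

Step 13
Reactants: 27 cross-conjugated dienone acetate with 14-OTBS
Product: 28 C14 alcohol
Conditions: HF·pyridine, THF, 0 °C to rt
Reagents that add atoms: none
Why: Acidic fluoride desilylation removes the hindered TBS group, and the mildly acidic base-free medium should suppress 1,2-acetyl migration from O15 to O14 and leave the dienone and all stereocentres intact.

Step 14
Reactants: 28 C14 alcohol
Product: 29 target CNP0144863.1
Conditions: Dess–Martin periodinane, CH2Cl2, 0 °C to rt
Reagents that add atoms: none
Why: Dess–Martin oxidation converts the secondary C14 carbinol into the ketone under near-neutral conditions, so that C13, which becomes epimerisable only now, keeps its R configuration and the tertiary acetate and dienone survive.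

Compound list
1 | (S)-(+)-linalool, (3S)-3,7-dimethylocta-1,6-dien-3-ol | C=C[C@@](C)(O)CCC=C(C)C | starting material
2 | (3S,6R)-6,7-epoxylinalool, (3S)-5-[(2R)-3,3-dimethyloxiran-2-yl]-3-methylpent-1-en-3-ol | C=C[C@@](C)(O)CC[C@H]1OC1(C)C | intermediate
3 | trimethylsilyl ether of 4, {[(3R,6S)-6-ethenyl-2,2,6-trimethyloxan-3-yl]oxy}trimethylsilane | C=C[C@]1(C)CC[C@@H](O[Si](C)(C)C)C(C)(C)O1 | intermediate
4 | pyranoid linalool oxide, (3R,6S)-6-ethenyl-2,2,6-trimethyloxan-3-ol (OH cis to the C6 methyl) | C=C[C@]1(C)CC[C@@H](O)C(C)(C)O1 | intermediate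
5 | (3R,6S)-6-ethenyl-2,2,6-trimethyloxan-3-yl methanesulfonate | C=C[C@]1(C)CC[C@@H](OS(C)(=O)=O)C(C)(C)O1 | intermediate
6 | (S)-but-3-yn-2-ol | C#C[C@H](C)O | starting material
7 | (S)-but-3-yn-2-yl methanesulfonate | C#C[C@H](C)OS(C)(=O)=O | intermediate
8 | 4,5-dimethylfuran-2-carbaldehyde | Cc1cc(C=O)oc1C | starting material
9 | (aR)-buta-1,2-dien-1-yl(iodo)indium methanesulfonate | [H]C(C)=[C@@]=C([H])[In](I)OS(C)(=O)=O | intermediate
10 | (1R,2R)-1-(4,5-dimethylfuran-2-yl)-2-methylbut-3-yn-1-ol (anti; 13R,14R) | C#C[C@@H](C)[C@@H](O)c1cc(C)c(C)o1 | intermediate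
11 | tert-butyl{[(1R,2R)-1-(4,5-dimethylfuran-2-yl)-2-methylbut-3-yn-1-yl]oxy}dimethylsilane | C#C[C@@H](C)[C@@H](O[Si](C)(C)C(C)(C)C)c1cc(C)c(C)o1 | intermediate
12 | lithium acetylide of 11 | [Li]C#C[C@@H](C)[C@@H](O[Si](C)(C)C(C)(C)C)c1cc(C)c(C)o1 | intermediate
13 | dimethyl[(3R,4R)-4-(tert-butyldimethylsilyloxy)-4-(4,5-dimethylfuran-2-yl)-3-methylbut-1-yn-1-yl]alane | C[Al](C)C#C[C@@H](C)[C@@H](O[Si](C)(C)C(C)(C)C)c1cc(C)c(C)o1 | intermediate
14 | (2S,5S)-2-ethenyl-2,6,6-trimethyl-1-oxoniabicyclo[3.1.0]hexane (cation of the aluminate ion pair) | C=C[C@]1(C)CC[C@@H]2[O+]1C2(C)C | intermediate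
15 | oxolane enyne, (2S,5S)-5-[(5R,6R)-6-(tert-butyldimethylsilyloxy)-6-(4,5-dimethylfuran-2-yl)-2,5-dimethylhex-3-yn-2-yl]-2-ethenyl-2-methyloxolane (vinyl and C10 trans) | C=C[C@]1(C)CC[C@H](O1)C(C)(C)C#C[C@@H](C)[C@@H](O[Si](C)(C)C(C)(C)C)c1cc(C)c(C)o1 | intermediate
16 | vicinal diol from the vinyl group of 15 (C5 carbinol unassigned) | OCC(O)[C@]1(C)CC[C@H](O1)C(C)(C)C#C[C@@H](C)[C@@H](O[Si](C)(C)C(C)(C)C)c1cc(C)c(C)o1 | intermediate
17 | alkynyl aldehyde, (2S,5S)-5-[(5R,6R)-6-(tert-butyldimethylsilyloxy)-6-(4,5-dimethylfuran-2-yl)-2,5-dimethylhex-3-yn-2-yl]-2-methyloxolane-2-carbaldehyde | O=C[C@]1(C)CC[C@H](O1)C(C)(C)C#C[C@@H](C)[C@@H](O[Si](C)(C)C(C)(C)C)c1cc(C)c(C)o1 | intermediate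
18 | C11=C12 cis-alkene analogue of 17 | O=C[C@]1(C)CC[C@H](O1)C(C)(C)/C=C\[C@@H](C)[C@@H](O[Si](C)(C)C(C)(C)C)c1cc(C)c(C)o1 | intermediate
19 | saturated furyl aldehyde, (2S,5S)-5-[(5R,6R)-6-(tert-butyldimethylsilyloxy)-6-(4,5-dimethylfuran-2-yl)-2,5-dimethylhexan-2-yl]-2-methyloxolane-2-carbaldehyde | O=C[C@]1(C)CC[C@H](O1)C(C)(C)CC[C@@H](C)[C@@H](O[Si](C)(C)C(C)(C)C)c1cc(C)c(C)o1 | intermediate
20 | furan endoperoxide of 19 (2,3,7-trioxabicyclo[2.2.1]hept-5-ene, bridgeheads C15 and C3 unassigned) | O=C[C@]1(C)CC[C@H](O1)C(C)(C)CC[C@@H](C)[C@@H](O[Si](C)(C)C(C)(C)C)C12C=C(C)C(C)(OO1)O2 | intermediate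
21 | Z-enedione, C14(OTBS)–C15(=O)–C1H=C2(Me)–C3(=O)–C4H3 with the two ketones cis | O=C[C@]1(C)CC[C@H](O1)C(C)(C)CC[C@@H](C)[C@@H](O[Si](C)(C)C(C)(C)C)C(=O)/C=C(/C)C(C)=O | intermediate
22 | 4-hydroxycyclopentenone aldehyde, (4R)-4-hydroxy-2-methylcyclopent-2-en-1-one carrying at C4 the (14R)-OTBS, (13R)-methyl chain to the (6S,9S)-oxolane-2-carbaldehyde | O=C[C@]1(C)CC[C@H](O1)C(C)(C)CC[C@@H](C)[C@@H](O[Si](C)(C)C(C)(C)C)[C@]1(O)C=C(C)C(=O)C1 | intermediate
23 | silyloxydiene, 15-O-TMS ether and C3/C4 trimethylsilyl enol ether of 22 | O=C[C@]1(C)CC[C@H](O1)C(C)(C)CC[C@@H](C)[C@@H](O[Si](C)(C)C(C)(C)C)[C@]1(O[Si](C)(C)C)C=C(C)C(O[Si](C)(C)C)=C1 | intermediate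
24 | bis-silyl aldol, 5,15-bis-O-TMS ether of 25 | C[Si](C)(C)O[C@@]12C=C(C)C(=O)C1C(O[Si](C)(C)C)[C@]1(C)CC[C@H](O1)C(C)(C)CC[C@@H](C)[C@H]2O[Si](C)(C)C(C)(C)C | intermediate
25 | macrocyclic aldol diol, 5,15-dihydroxy-14-OTBS twelve-membered ring (6S,9S,13R,14R,15S; C4 and C5 mixed) | O[C@@]12C=C(C)C(=O)C1C(O)[C@]1(C)CC[C@H](O1)C(C)(C)CC[C@@H](C)[C@H]2O[Si](C)(C)C(C)(C)C | intermediate
26 | 5,15-diacetate of 25 | CC(=O)O[C@@]12C=C(C)C(=O)C1C(OC(C)=O)[C@]1(C)CC[C@H](O1)C(C)(C)CC[C@@H](C)[C@H]2O[Si](C)(C)C(C)(C)C | intermediate
27 | cross-conjugated dienone acetate, (4E)-15-acetoxy-14-OTBS macrocycle (6S,9S,13R,14R,15S) | CC(=O)O[C@@]12C=C(C)C(=O)/C1=C/[C@]1(C)CC[C@H](O1)C(C)(C)CC[C@@H](C)[C@H]2O[Si](C)(C)C(C)(C)C | intermediate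
28 | C14 alcohol, (4E)-15-acetoxy-14-hydroxy macrocycle (6S,9S,13R,14R,15S) | CC(=O)O[C@@]12C=C(C)C(=O)/C1=C/[C@]1(C)CC[C@H](O1)C(C)(C)CC[C@@H](C)[C@H]2O | intermediate
29 | CNP0144863.1, (4E,6S,9S,13R,15S)-15-acetoxy-6,9-epoxyjatropha-1,4-diene-3,14-dione | CC(=O)O[C@@]12C=C(C)C(=O)/C1=C/[C@]1(C)CC[C@H](O1)C(C)(C)CC[C@@H](C)C2=O | target

Total step count: 14. Longest linear sequence: 11 steps (1–3, then 7–14; the branch 4–6, then 7–14, is equally long).

Steps most likely to fail

1. Step 7 (Proposed new method).
- What may go wrong: the cationic C10 may lose a proton faster than it accepts the alkynyl ligand. Methyl may be transferred in place of alkynyl. The alane may ionise the furfuryl silyl ether.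
- Fallback, all known chemistry: the event is split into its two established halves.
- Setting out from 5, buffered solvolysis (H2O–dioxane, CaCO3, 80 °C) performs the same oxane-to-oxolane contraction with water as the nucleophile. It should give trans-furanoid linalool oxide F1.
- TMSCl with catalytic BiCl3 converts F1 into the tertiary chloride F2.
- The established coupling of tertiary alkyl chlorides with alkynylalanes (13, ClCH2CH2Cl, 0 °C) comes back to the route at 15.

2. Step 11.
- What may go wrong: oligomerisation may outrun closure of the twelve-membered ring between two hindered carbons. Retro-aldol opening of the C15 carbinol may occur before it is silylated.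
- Fallback: the enolate is made reductively at the very carbon that must react, without base or Lewis acid.
- Setting out from 22, silylation to 23 (TMSOTf, excess Et3N, −78 °C) and bromination with NBS should give the C4 bromo ketone F3.
- SmI2 in THF at −78 °C under high dilution effects an intramolecular Reformatsky-type aldol to the C15-O-trimethylsilyl aldol F4.
- Brief treatment with 1 M HCl in THF comes back to the route at 25.

3. Step 2.
- What may go wrong: 5-exo attack of the C6 oxygen at C9 may outrun 6-endo attack at C10. Proton loss from the activated epoxide may lead to an allylic silyl ether.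
- Fallback: the oxane is closed on a bromonium ion instead of an epoxide.
- Setting out from 1, bromonium-induced Markovnikov cyclisation (NBS, (CF3)2CHOH, 0 °C) places the oxygen on the tertiary carbon.
- The (3R,6S)-bromo-oxane F5 is separated by chromatography from its C9 epimer.
- F5 takes the place of 5 under the conditions of step 7, where the alane abstracts bromide, and comes back to the route at 15.
- The price is that C9 is then secured by separation and not by a reagent.

Further compounds
F1 | step 7 | trans-furanoid linalool oxide, 2-[(2S,5S)-5-ethenyl-5-methyloxolan-2-yl]propan-2-ol | C=C[C@]1(C)CC[C@H](O1)C(C)(C)O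
F2 | step 7 | tertiary chloride, (2S,5S)-5-(2-chloropropan-2-yl)-2-ethenyl-2-methyloxolane | C=C[C@]1(C)CC[C@H](O1)C(C)(C)Cl
F3 | step 11 | C4 bromo ketone, 15-O-TMS ether of 22 brominated at C4 (C4 unassigned) | O=C[C@]1(C)CC[C@H](O1)C(C)(C)CC[C@@H](C)[C@@H](O[Si](C)(C)C(C)(C)C)[C@]1(O[Si](C)(C)C)C=C(C)C(=O)C1Br
F4 | step 11 | C15-O-trimethylsilyl aldol, 15-O-TMS ether of 25 | C[Si](C)(C)O[C@@]12C=C(C)C(=O)C1C(O)[C@]1(C)CC[C@H](O1)C(C)(C)CC[C@@H](C)[C@H]2O[Si](C)(C)C(C)(C)C
F5 | step 2 | (3R,6S)-bromo-oxane, (3R,6S)-3-bromo-6-ethenyl-2,2,6-trimethyloxane | C=C[C@]1(C)CC[C@@H](Br)C(C)(C)O1
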